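**Plan**

- Numbering: oxygenated ring C1' (C–Me), C2' (=CH), C3' (CHOH), C4' (oxirane C bearing the CH2), C5' (oxirane CH), C6' (C=O); decalin as in drimanes, C11 being the CH2 on C9.
- Retrosynthesis: C6'=O from a dimethyl ketal, C3'–OH from C3'=O, the oxirane from C4'=C5' of a quinone monoketal, and that from a para-methoxyphenol; the arene is then cut at C3'–C4' and C5'–C6'.
- Enabling feature: the ring has O on C3' and C6' (para), Me on C1' and CH2R on C4' (para), H on C2' and C5'. A 4-alkenyl-4-methoxy-3-methylcyclobutenone (its carbons become C3', C2', C1', C6') gives exactly this when it takes the alkene carbons C5' and C4' into the ring, with C6'–O methylated and C3'–OH free.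
- Decalin: C8–CH3 is cut (triflate/methyl coupling) and the rest traced to levopimaric acid, whose ring A/B carries the 4α-carboxyl, 4β-Me, 5α-H, 9α-H and 10β-Me; ozonolysis of its ring C diene leaves the C8 ketone and the C11–C12 aldehyde.
- Forward order: ring A/B from the pool, ring C cleavage, alkyne, 7,8-alkene with C8-Me, (E)-alkenyl iodide, union with 3-methylcyclobutenedione, ring expansion to the arene, dearomatisation, epoxidation, reduction, deprotection.
- Stereochemistry: decalin centres from levopimaric acid; oxirane carbons by cinchona-ammonium-controlled nucleophilic epoxidation (diastereomers, separable); C3' by hydride delivery syn to the oxirane oxygen.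

Key step: step 11

Assumption: levopimaric acid is bought from a research supplier (it is also obtained from pine oleoresin through its 2-amino-2-methylpropan-1-ol salt).
Notation: "D" is the decalin residue (drimane numbering) 4α-(tert-butyldimethylsilyloxymethyl)-4β,8,10β-trimethyl-trans-decal-7-en-9β-yl with 5α-H and 9α-H; TBS = tert-butyldimethylsilyl.

**Route**

Step 1
Reactants: 1 levopimaric acid
Product: 2 levopimarinol (abieta-8(14),12-dien-18-ol)
Conditions: LiAlH4, THF, 0 °C to reflux; aqueous work-up
Reagents that add atoms: none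
Why: Hydride reduction of the hindered C4 carboxylic acid to the primary alcohol leaves the diene and all stereocentres untouched.

Step 2
Reactants: 2 levopimarinol
Product: 3 levopimarinol TBS ether
Conditions: t-BuMe2SiCl, imidazole, DMF, rt
Reagents that add atoms: tert-butyldimethylsilyl chloride, CC(C)(C)[Si](C)(C)Cl
Why: Imidazole-promoted silylation masks the primary alcohol against the bases, organometallics and oxidants that follow.

Step 3
Reactants: 3 levopimarinol TBS ether
Product: 4 keto aldehyde (C8 ketone, 9β-CH2CHO)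
Conditions: O3, CH2Cl2/MeOH, −78 °C; then Me2S, −78 °C to rt
Reagents that add atoms: ozone, [O-][O+]=O
Why: Exhaustive ozonolysis with reductive work-up cleaves C8=C14 and C12=C13, excising C13–C17 and leaving the C8 ketone and the C12 aldehyde; the 9β side chain is equatorial and is the stable epimer next to the new ketone.

Step 4
Reactants: 4 keto aldehyde
Product: 5 keto alkyne (C8 ketone, 9β-propargyl)
Conditions: dimethyl (1-diazo-2-oxopropyl)phosphonate, K2CO3, MeOH, 0 °C to rt
Reagents that add atoms: dimethyl (1-diazo-2-oxopropyl)phosphonate, CC(=O)C(=[N+]=[N-])P(=O)(OC)OC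
Why: Seyferth–Gilbert homologation with the Ohira–Bestmann reagent converts the aldehyde, not the ketone, into the terminal alkyne, and any epimerisation at C9 under carbonate returns the equatorial side chain.

Step 5
Reactants: 5 keto alkyne
Product: 7 enol triflate, via potassium enolate 6 (not isolated)
Conditions: KN(SiMe3)2, THF, −78 °C; then PhNTf2, −78 to 0 °C
Reagents that add atoms: N-phenylbis(trifluoromethanesulfonimide), O=S(=O)(N(c1ccccc1)S(=O)(=O)C(F)(F)F)C(F)(F)F
Why: Kinetic deprotonation by the bulky amide takes the unhindered C7 methylene, not the tertiary C9–H next to quaternary C10, and O-triflation fixes the 7,8-double bond (kinetic enol triflate formation).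

Step 6
Reactants: 7 enol triflate
Product: 8 alkyne D–CH2–C≡CH
Conditions: MeMgBr, Fe(acac)3 (5 mol %), THF/N-methylpyrrolidone, −30 to 0 °C
Reagents that add atoms: methylmagnesium bromide, C[Mg]Br
Why: Iron-catalysed Kumada-type coupling of the alkenyl triflate with MeMgBr installs the C8 methyl group with the double bond held at C7–C8.

Step 7
Reactants: 8 alkyne D–CH2–C≡CH
Product: 10 (E)-alkenyl iodide D–CH2–CH=CH–I, via alkenylzirconocene chloride 9 (not isolated)
Conditions: Cp2Zr(H)Cl, THF, rt; then I2, 0 °C
Reagents that add atoms: iodine, II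
Why: Schwartz hydrozirconation adds Zr–H syn and terminally to the alkyne far faster than to the trisubstituted alkene, and iodinolysis with retention gives the (E)-iodide.

Step 8
Reactants: 11 diisopropyl squarate
Product: 12 4-hydroxy-2,3-diisopropoxy-4-methylcyclobut-2-en-1-one
Conditions: MeLi, THF, −78 °C; aq. NH4Cl
Reagents that add atoms: methyllithium, [Li]C
Why: 1,2-Addition of MeLi to one of the two equivalent ketone carbonyls stops at the mono-adduct because the remaining carbonyl is a vinylogous ester.

Step 9
Reactants: 12 4-hydroxy-2,3-diisopropoxy-4-methylcyclobut-2-en-1-one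
Product: 14 3-methylcyclobut-3-ene-1,2-dione, via diol 13 (not isolated)
Conditions: i-Bu2AlH, THF, −78 to 0 °C; then aq. HCl, CH2Cl2, rt
Reagents that add atoms: none
Why: 1,2-Reduction of the vinylogous ester carbonyl gives the vicinal diol, whose two allylic carbinols ionise in acid with hydrolysis of both enol ethers (Stork–Danheiser-type transposition) to the dione.

Step 10
Reactants: 10 (E)-alkenyl iodide; 14 3-methylcyclobut-3-ene-1,2-dione
Product: 17 4-alkenyl-4-methoxy-3-methylcyclobut-2-en-1-one, via alkenyllithium 15 (not isolated), via lithium alkoxide 16 (not isolated)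
Conditions: t-BuLi (2 equiv), Et2O, −78 °C; add to 14 in THF, −78 °C; then MeOTf, −78 to −20 °C
Reagents that add atoms: methyl trifluoromethanesulfonate, COS(=O)(=O)C(F)(F)F
Why: Iodine–lithium exchange with retention gives the (E)-alkenyllithium, which adds 1,2 to the more electrophilic carbonyl of 14 (the one on the methyl-bearing carbon, the other being deactivated by the β-methyl as in 3-alkoxycyclobutenediones), and O-methylation traps the alkoxide; the new quaternary carbon forms as both epimers, which converge in step 11.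

Step 11
Reactants: 17 4-alkenyl-4-methoxy-3-methylcyclobut-2-en-1-one
Product: 20 phenol 2-(D–CH2)-4-methoxy-5-methylphenol, via dienylketene 18 (not isolated), via cyclohexadienone 19 (not isolated)
Conditions: toluene, 110 °C, argon
Reagents that add atoms: none
Why: On heating, the cyclobutenone opens by conrotatory 4π cleavage of its C3'–C6' bond, the methoxy donor on C6' rotating outward so that the alkenyl group turns inward and ends cis to the ketene (18). Disrotatory 6π electrocyclisation then joins the ketene carbon C3' to the alkene terminus C4' (the one ring closed, six-membered, by electrocyclisation) and dienone 19 tautomerises to the arene; the closest known reaction type is the Moore rearrangement of 4-alkenyl-4-alkoxycyclobutenones to hydroquinone monoethers. The four-membered ring (C3', C2', C1', C6') thus grows by the two alkene carbons C5' and C4', which sets OH and OMe para, methyl and CH2R para, and leaves C3'–OH free while C6'–O is methylated. No stereocentre is created, since both epimers of 17 converge and the sp3 centre of 19 is lost on aromatisation. The selectivity needed is inward rotation of the alkenyl group, secured by the stronger donor OMe on the same carbon, and the (E)-alkene keeps the bulky CH2R group outside the closing ring. The neutral, reagent-free conditions spare the silyl ether, the trisubstituted alkene and C9.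

Step 12
Reactants: 20 phenol
Product: 21 quinone monoketal (4,4-dimethoxy-5-methyl-2-(D–CH2)cyclohexa-2,5-dien-1-one)
Conditions: PhI(OAc)2, MeOH, 0 °C
Reagents that add atoms: methanol, CO
Why: Oxidative dearomatisation of the para-methoxyphenol with methanol capture at the methoxy-bearing carbon places the ketal at C6' and the free carbonyl at C3' (quinone monoketal formation).

Step 13
Reactants: 21 quinone monoketal
Product: 22 epoxy ketone (oxirane at C4'–C5')
Conditions: t-BuOOH, aq. NaOH, N-benzylcinchoninium or N-benzylcinchonidinium chloride (20 mol %, the one pseudoenantiomer that furnishes 22), toluene, 0 °C to rt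
Reagents that add atoms: tert-butyl hydroperoxide, CC(C)(C)OO
Why: In this Weitz–Scheffer epoxidation under chiral phase transfer the peroxide anion attacks the hydrogen-bearing β-carbon C5' rather than the methyl-bearing C1' and the enolate closes the oxirane on C4'; the ion-paired ammonium cation is expected to direct attack to the face giving the target configuration, by analogy with cinchona-ammonium epoxidations of 4,4-dimethoxycyclohexadienones, and since the drimane is enantiopure the other epoxide is a diastereomer removed by chromatography.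

Step 14
Reactants: 22 epoxy ketone
Product: 23 epoxy alcohol (C3'–OH trans to the oxirane oxygen)
Conditions: i-Bu2AlH, CH2Cl2, −78 °C; aq. potassium sodium tartrate
Reagents that add atoms: none
Why: In this 1,2-reduction hydride is expected on the face syn to the oxirane oxygen (aluminium coordinated to it) and anti to the bulky CH2–decalin group on the adjacent quaternary carbon, giving the alcohol trans to the epoxide oxygen; ketal and epoxide are inert at −78 °C.

Step 15
Reactants: 23 epoxy alcohol
Product: 24 Epoxypholamin B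
Conditions: 48% aq. HF, MeCN, 0 °C to rt
Reagents that add atoms: water, O
Why: Acetal hydrolysis frees the C6' ketone and fluoride-assisted desilylation frees the primary alcohol in one operation, under mild acid that the epoxy alcohol and the trisubstituted alkene tolerate.

**Compound list**

1 | levopimaric acid (abieta-8(14),12-dien-18-oic acid) | CC(C)C1=CC[C@H]3C(=C1)CC[C@H]4[C@](C)(C(=O)O)CCC[C@]34C | starting material
2 | levopimarinol (abieta-8(14),12-dien-18-ol) | CC(C)C1=CC[C@H]3C(=C1)CC[C@H]4[C@](C)(CO)CCC[C@]34C | intermediate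
3 | levopimarinol TBS ether | CC(C)C1=CC[C@H]3C(=C1)CC[C@H]4[C@](C)(CO[Si](C)(C)C(C)(C)C)CCC[C@]34C | intermediate
4 | keto aldehyde: trans-decalin with C8 ketone, 9β-CH2CHO, 4α-CH2OTBS, 4β-Me, 10β-Me | O=CC[C@H]3C(=O)CC[C@H]4[C@](C)(CO[Si](C)(C)C(C)(C)C)CCC[C@]34C | intermediate
5 | keto alkyne: as 4 with 9β-propargyl | C#CC[C@H]3C(=O)CC[C@H]4[C@](C)(CO[Si](C)(C)C(C)(C)C)CCC[C@]34C | intermediate
6 | potassium C7-enolate of 5 (formed in the flask) | [K+].C#CC[C@H]3C([O-])=CC[C@H]4[C@](C)(CO[Si](C)(C)C(C)(C)C)CCC[C@]34C | intermediate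
7 | enol triflate: 8-trifloxy-7-ene with 9β-propargyl | C#CC[C@H]3C(OS(=O)(=O)C(F)(F)F)=CC[C@H]4[C@](C)(CO[Si](C)(C)C(C)(C)C)CCC[C@]34C | intermediate
8 | alkyne D–CH2–C≡CH | C#CC[C@H]3C(C)=CC[C@H]4[C@](C)(CO[Si](C)(C)C(C)(C)C)CCC[C@]34C | intermediate
9 | (E)-alkenylzirconocene chloride D–CH2–CH=CH–Zr(Cl)Cp2 (formed in the flask) | [cH-]1cccc1.[cH-]1cccc1.Cl[Zr+2]/C=C/C[C@H]3C(C)=CC[C@H]4[C@](C)(CO[Si](C)(C)C(C)(C)C)CCC[C@]34C | intermediate
10 | (E)-alkenyl iodide D–CH2–CH=CH–I | I/C=C/C[C@H]3C(C)=CC[C@H]4[C@](C)(CO[Si](C)(C)C(C)(C)C)CCC[C@]34C | intermediate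
11 | diisopropyl squarate (3,4-diisopropoxycyclobut-3-ene-1,2-dione) | CC(C)OC1=C(OC(C)C)C(=O)C1=O | starting material
12 | 4-hydroxy-2,3-diisopropoxy-4-methylcyclobut-2-en-1-one (racemic) | CC(C)OC1=C(OC(C)C)C(C)(O)C1=O | intermediate
13 | 3,4-diisopropoxy-1-methylcyclobut-3-ene-1,2-diol (formed in the flask) | CC(C)OC1=C(OC(C)C)C(C)(O)C1O | intermediate
14 | 3-methylcyclobut-3-ene-1,2-dione | CC1=CC(=O)C1=O | intermediate
15 | (E)-alkenyllithium D–CH2–CH=CH–Li (formed in the flask) | [Li]/C=C/C[C@H]3C(C)=CC[C@H]4[C@](C)(CO[Si](C)(C)C(C)(C)C)CCC[C@]34C | intermediate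
16 | lithium alkoxide of the 1,2-adduct (formed in the flask; both epimers) | [Li+].[O-]C1(/C=C/C[C@H]3C(C)=CC[C@H]4[C@](C)(CO[Si](C)(C)C(C)(C)C)CCC[C@]34C)C(C)=CC1=O | intermediate
17 | 4-methoxy-3-methyl-4-[(E)-3-D-prop-1-enyl]cyclobut-2-en-1-one (both epimers at the ring quaternary carbon) | COC1(/C=C/C[C@H]3C(C)=CC[C@H]4[C@](C)(CO[Si](C)(C)C(C)(C)C)CCC[C@]34C)C(C)=CC1=O | intermediate
18 | dienylketene, alkenyl group cis to the ketene (formed in the flask) | O=C=C/C(C)=C(OC)\C=C\C[C@H]3C(C)=CC[C@H]4[C@](C)(CO[Si](C)(C)C(C)(C)C)CCC[C@]34C | intermediate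
19 | 4-methoxy-3-methyl-6-(D–CH2)cyclohexa-2,4-dien-1-one (formed in the flask) | COC1=CC(C[C@H]3C(C)=CC[C@H]4[C@](C)(CO[Si](C)(C)C(C)(C)C)CCC[C@]34C)C(=O)C=C1C | intermediate
20 | 2-(D–CH2)-4-methoxy-5-methylphenol | COc1cc(C[C@H]3C(C)=CC[C@H]4[C@](C)(CO[Si](C)(C)C(C)(C)C)CCC[C@]34C)c(O)cc1C | intermediate
21 | 4,4-dimethoxy-5-methyl-2-(D–CH2)cyclohexa-2,5-dien-1-one | COC1(OC)C=C(C[C@H]3C(C)=CC[C@H]4[C@](C)(CO[Si](C)(C)C(C)(C)C)CCC[C@]34C)C(=O)C=C1C | intermediate
22 | epoxy ketone: oxirane on C4'–C5' of 21, quaternary oxirane carbon R, oxirane CH S | CC1=CC(=O)[C@]2(C[C@H]3C(C)=CC[C@H]4[C@](C)(CO[Si](C)(C)C(C)(C)C)CCC[C@]34C)O[C@@H]2C1(OC)OC | intermediate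
23 | epoxy alcohol: C3' carbinol R, trans to the oxirane oxygen; dimethyl ketal at C6' | CC1=C[C@@H](O)[C@]2(C[C@H]3C(C)=CC[C@H]4[C@](C)(CO[Si](C)(C)C(C)(C)C)CCC[C@]34C)O[C@@H]2C1(OC)OC | intermediate
24 | Epoxypholamin B | CC1=C[C@@H](O)[C@]2(C[C@H]3C(C)=CC[C@H]4[C@](C)(CO)CCC[C@]34C)O[C@@H]2C1=O | target

**Step count and risks**

Total: 15 steps. Longest linear sequence: 13 steps (steps 1–7 and 10–15 from levopimaric acid); steps 8–9 form the short branch.

Steps most likely to fail:

1. Step 10. The alkenyllithium may attack the other carbonyl of 14 or deprotonate its methyl group, which would give the wrong substitution pattern after ring expansion. Fallback, setting out from 11 and 10 and returning at 17: diisopropyl squarate 11 is reduced with LiAlH(OtBu)3 to 4-hydroxy-2,3-diisopropoxycyclobut-2-en-1-one F1, and aqueous HCl converts this to 3-isopropoxycyclobut-3-ene-1,2-dione F2. Alkenyllithium 15 (from 10) adds only to its non-vinylogous carbonyl, and MeOTf gives 3-isopropoxy-4-methoxy-4-alkenylcyclobut-2-en-1-one F3. MeLi then adds 1,2 to the vinylogous ester carbonyl to give the tertiary alcohol F4, and dilute acid (Stork–Danheiser transposition) delivers 17 with the regiochemistry fixed by construction.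

2. Step 13. The ammonium salt may give poor facial selectivity in the peroxide addition. Fallback, setting out from 21 and returning at 23: unselective epoxidation (H2O2, LiOH, MeOH) gives 22 together with the epoxide-epimeric ketone F5. Reduction of the mixture with i-Bu2AlH gives 23 and the diastereomeric epoxy alcohol F6. A lipase (Burkholderia cepacia lipase, vinyl acetate) acylates the R-configured carbinol of 23 to the acetate F7, which is separated from unreacted F6 and returned to 23 with K2CO3 in MeOH.

3. Step 14. Hydride may instead be delivered anti to the oxirane oxygen, giving the epimeric carbinol. Fallback, setting out from 22 and returning at 23: reduction under conditions favouring that sense (NaBH4, MeOH, −78 °C) gives the syn epoxy alcohol F8. Mitsunobu inversion (4-nitrobenzoic acid, PPh3, diisopropyl azodicarboxylate) gives the 4-nitrobenzoate F9 with the target configuration, and K2CO3 in MeOH releases 23.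

**Further compounds**

F1 | step 10 | 4-hydroxy-2,3-diisopropoxycyclobut-2-en-1-one | CC(C)OC1=C(OC(C)C)C(O)C1=O
F2 | step 10 | 3-isopropoxycyclobut-3-ene-1,2-dione | CC(C)OC1=CC(=O)C1=O
F3 | step 10 | 3-isopropoxy-4-methoxy-4-[(E)-3-D-prop-1-enyl]cyclobut-2-en-1-one | COC1(/C=C/C[C@H]3C(C)=CC[C@H]4[C@](C)(CO[Si](C)(C)C(C)(C)C)CCC[C@]34C)C(OC(C)C)=CC1=O
F4 | step 10 | 3-isopropoxy-4-methoxy-1-methyl-4-[(E)-3-D-prop-1-enyl]cyclobut-2-en-1-ol | COC1(/C=C/C[C@H]3C(C)=CC[C@H]4[C@](C)(CO[Si](C)(C)C(C)(C)C)CCC[C@]34C)C(OC(C)C)=CC1(C)O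
F5 | step 13 | epoxide-epimeric epoxy ketone (both oxirane carbons inverted relative to 22) | CC1=CC(=O)[C@@]2(C[C@H]3C(C)=CC[C@H]4[C@](C)(CO[Si](C)(C)C(C)(C)C)CCC[C@]34C)O[C@H]2C1(OC)OC
F6 | step 13 | diastereomeric epoxy alcohol (all three ring centres inverted relative to 23) | CC1=C[C@H](O)[C@@]2(C[C@H]3C(C)=CC[C@H]4[C@](C)(CO[Si](C)(C)C(C)(C)C)CCC[C@]34C)O[C@H]2C1(OC)OC
F7 | step 13 | acetate of 23 | CC1=C[C@@H](OC(C)=O)[C@]2(C[C@H]3C(C)=CC[C@H]4[C@](C)(CO[Si](C)(C)C(C)(C)C)CCC[C@]34C)O[C@@H]2C1(OC)OC
F8 | step 14 | syn epoxy alcohol (C3' epimer of 23) | CC1=C[C@H](O)[C@]2(C[C@H]3C(C)=CC[C@H]4[C@](C)(CO[Si](C)(C)C(C)(C)C)CCC[C@]34C)O[C@@H]2C1(OC)OC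
F9 | step 14 | 4-nitrobenzoate of 23 | CC1=C[C@@H](OC(=O)c5ccc(cc5)[N+](=O)[O-])[C@]2(C[C@H]3C(C)=CC[C@H]4[C@](C)(CO[Si](C)(C)C(C)(C)C)CCC[C@]34C)O[C@@H]2C1(OC)OC
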